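## Structural features

The target 18 is a flavone. Benzene ring A and 4-pyranone ring C share the C4a–C8a bond, and benzene ring B is attached to C2 of ring C through the single C2–C1' bond. Ring A is substituted everywhere except C8 (OMe on C5, C6 and C7, O1 on C8a, the C4 carbonyl on C4a), while ring B carries OH on C3' and OMe on C4' and C5'. There is no stereocentre and no stereogenic double bond, so no neighbouring stereocentres need relating and every selectivity question is regiochemical or chemoselective. Three groups are fragile: the C5 methoxy group, peri to the C4 carbonyl and stripped by chelating Lewis acids such as BCl3 or AlCl3; the vinylogous ester O1–C2=C3–C4=O, opened by hydroxide and saturated by forcing hydrogenation; and the 3'-phenol, which traps arynes and quenches organolithiums and so must be masked for most of the route. The real difficulty is to keep one of six phenolic oxygens free while five are methyl ethers, and to place the acyl carbon C4 on C4a, the most crowded carbon of ring A, between C5–OMe and C8a–O1. The key step exploits the adjacency of C8a (oxygen-bearing, next to C8–H) and C4a (acyl-bearing, next to C5–OMe), which is the pattern left when a nucleophile and an electrophile add across an aryne flanked by a methoxy group.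

## Logic of the disconnections

**18 ⇒ 17.** The bond cut is the O–CH2 bond of a benzyl ether on the C3' oxygen. The free phenol would be arylated by 14 and would quench 11. A benzyl group is inert to organolithiums, fluoride, hot carboxylate and nucleophilic amines, and it leaves under neutral conditions that cannot touch the C5 methoxy group. The gain is that the single free OH of 18 is marked from the first step of the ring-B branch. The forward step must cleave the benzylic C–O bond without saturating C2=C3.

**17 ⇒ 16.** The O1–C2 bond is cut, which opens ring C. Since 16 is an isomer of 17, no dehydrogenation is needed after closure, unlike chalcone or flavanone routes. The gain is one ring fewer and a linear C4–C3–C2 chain between two arenes. The forward step must send the phenol oxygen to the β-carbon C2 (6-endo) and not to the α-carbon C3 (5-exo).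

**16 ⇒ 7 + 12.**
- **Bonds cut:** both bonds that tie ring A to the rest, C8a–O1 and C4a–C4. They sit on adjacent carbons, so both trace back to the triple bond of 14, released from 7.
- **Reason:** O1, C4, C3, C2 and ring B all arrive in one piece from 12. This avoids any Lewis-acid acylation of the crowded, demethylation-prone ring.
- **Gain:** the skeleton splits into two halves of nine and eighteen carbons, each three steps from a catalogue compound.
- **Demands:** oxygen must add at C8a, the acyl shift in 15 must outrun protonation, and ring C must stay open. For the last two reasons 12 is used as its dried salt 13 and not as the free acid.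

**12 ⇒ 10.** The C3–C4 bond is cut, and C4 is traced to carbon dioxide. Acetylide 11 is produced in any case when 10 is treated with base, so trapping it directly saves isolating the terminal alkyne. The gain is one carbon and one step. The forward step needs clean double elimination and metalation without lithiation of ring B or rearrangement of the benzyl ether.

**10 ⇒ 9.** The C2=C3 bond is cut, with C3 coming from a one-carbon phosphorus ylide. An aldehyde is the cheapest handle for C2 on ring B. The forward olefination must tolerate three aryl ethers, which it does under neutral conditions.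

**9 ⇒ 8.** The benzyl–oxygen bond is cut. In 8 the methylation pattern of ring B is already correct, so no selective methylation or demethylation is ever needed. The forward step is a simple O-alkylation of the only acidic site.

**7 ⇒ 4.** The O–S bond of the sulfonate and the C–Si bond at the future C4a are cut, and silicon is traced back to the neighbouring oxygen. Intramolecular delivery places silicon in the crowded position between two oxygen substituents, through 5 and 6. The original phenol oxygen becomes the leaving group, and O1 of 18 comes from 12. The forward step needs halogen–metal exchange faster than attack at silicon, and a non-acidic work-up.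

**4 ⇒ 2 + 3.** The O–Si bond is cut. Reagent 3 gives only a volatile by-product, so 4 can be carried on as crude material.

**2 ⇒ 1.** The C–Br bond at the future C4a is cut. In 1 the para position is blocked and the two ortho positions are equivalent by symmetry, so only one monobromide is possible. The forward step has only to stop after one bromination and avoid oxidising the ring.

## Other disconnections considered

**Alternative 1:**
- **Cut and forward step:** the only bond cut is C8a–O1, and ring C is closed last by C–H oxidation. 2',3',4'-Trimethoxyacetophenone A1 and methyl 3,4-dimethoxy-5-(tosyloxy)benzoate A2 would be joined by a Claisen condensation to the diaryl diketone A3. A divalent palladium carboxylate with a terminal oxidant would then have to bond the enol oxygen on the ring-B side to the ortho C–H carbon of the trimethoxybenzoyl ring. This would give the 3'-O-tosyl flavone A4, and sulfonate cleavage would give 18.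
- **In favour:** the building blocks are cheap and no cryogenic or aryne chemistry is needed. Regiochemistry is as unambiguous as in the chosen plan, because the second ortho position carries OMe. At about four steps against nine it is clearly better in step economy.
- **Against, mechanism:** 1,3-diketones bind divalent palladium as stable O,O-chelates, which hold the metal away from C8a. Palladation directed by the enol oxygen would need a seven-membered palladacycle. The C4 carbonyl could direct through a five-membered palladacycle, but the enol oxygen is then poorly placed for C–O reductive elimination.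
- **Against, compatibility:** oxidants strong enough to drive that elimination also attack the doubly activated C3 position and the two electron-rich rings. Basic removal of the sulfonate threatens ring C.
- **Comparison:** the nearest established chemistry is phenol- or alcohol-directed C–H/C–O cyclisation and ketone-directed ortho-hydroxylation, not enol O-arylation. The central step would be unproven on this substrate class, whereas the chosen key step belongs to a known reaction type.

**Alternative 2:**
- **Cut and forward step:** the cuts are C4a–C4 and O1–C2, with C4 at the aldehyde oxidation level. Phenol 1 and (E)-3-[3-(benzyloxy)-4,5-dimethoxyphenyl]prop-2-enal A5 (from 9 by a two-carbon Wittig homologation) would condense under arylboronic acid mediation. Loss of water and an oxa-6π electrocyclisation would then give the racemic 2H-chromene A6.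
- **In favour:** 1 is used directly, without bromination, silylation or triflation. Its symmetry makes the regiochemistry equal to that of the chosen plan at lower cost. The step forms two bonds and one ring, one ring more than the chosen key step.
- **Against:** A6 lies four electrons below 17. C4 must be oxygenated in preference to C3, for instance by a Wacker-type oxidation to the racemic flavanone A7, which must then be dehydrogenated to 17. Quinone oxidants would be expected to lead toward the flavylium cation and not to the C4 ketone. A C2 stereocentre is made only to be destroyed. 2-Aryl-2H-chromenes are sensitive to acid and light, and β-aryl enals are less willing partners than β,β-dialkyl enals.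
- **Comparison:** the total count (six to seven steps) is lower than nine, but every step is linear. The longest sequence is therefore equal to or longer than six, and the late oxidations act on a very electron-rich ring A, where the chosen plan needs no redox adjustment.

**Alternative 3:**
- **Cut and forward step:** carbon C3 is excised, that is, the bonds C2–C3 and C3–C4 are cut. The racemic 2-aryl-4,5,6-trimethoxybenzofuran-3(2H)-one A8 would be silylated to the 3-siloxybenzofuran A9. Dichlorocarbene A10 would add to its C2=C3 bond, and the adduct would open with loss of chloride and silyl to the 3-chloro flavone A11. Hydrogenolysis would then have to remove both chlorine and benzyl.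
- **In favour:** dihalocarbene homologation of silyl enol ethers to α-chloroenones is established for carbocyclic ketones. The combined final hydrogenolysis would make the end-game as short as that of the chosen plan.
- **Against:** A8 already contains the acyl bond at the crowded ring-A carbon, so the main problem is postponed and not solved. A8 is doubly activated at C2 and prone to autoxidation. The double bond of A9 is tetrasubstituted, part of an aromatic furan and shielded by the peri methoxy group. The electrophilic A10 may prefer the electron-rich arenes, and hydroxide-based carbene generation would hydrolyse the silyl ether. A chlorine atom is introduced only to be removed.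
- **Comparison:** the route would not be shorter than nine steps. It builds a five-membered ring in order to expand it, whereas the chosen plan brings C2, C3 and C4 in as one intact chain.

Key step: step 7

Remark on the chemistry: 18 has no stereocentre, so the route SMILES carry no stereodescriptors. The atom mapping of 7, 12 and 16 onto 18 was checked and needs no correction. The only design change is that 12 enters the key step as its dried cesium salt 13. Compounds 1, 3 and 8 are taken as catalogue chemicals.

## Steps

**Step 1**
Reactants: 1 3,4,5-trimethoxyphenol
Product: 2 2-bromo-3,4,5-trimethoxyphenol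
Conditions: NBS (1.0 equiv, in portions), CH2Cl2, −40 → 0 °C, dark
Reagents that add atoms: N-bromosuccinimide, O=C1CCC(=O)N1Br
Why: Electrophilic aromatic bromination; the para position is blocked and the two ortho positions are equivalent, so only one monobromide can form. One equivalent of NBS at low temperature limits a second bromination and oxidation of the electron-rich phenol.

**Step 2**
Reactants: 2 2-bromo-3,4,5-trimethoxyphenol; 3 hexamethyldisilazane
Product: 4 (2-bromo-3,4,5-trimethoxyphenoxy)trimethylsilane
Conditions: THF, reflux; evaporation under vacuum, crude carried on
Reagents that add atoms: none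
Why: O-Silylation of a phenol with a disilazane; the only by-product is volatile, so the moisture-sensitive silyl ether needs no aqueous work-up or chromatography.

**Step 3**
Reactants: 4 (2-bromo-3,4,5-trimethoxyphenoxy)trimethylsilane
Product: 7 3,4,5-trimethoxy-2-(trimethylsilyl)phenyl trifluoromethanesulfonate, via 2-lithio silyl ether 5 (not isolated), via lithium 2-silylphenoxide 6 (not isolated)
Conditions: n-BuLi (1.1 equiv), THF, −100 → −78 °C; Tf2O (1.2 equiv), −100 → −78 °C; aq. NaHCO3; Et3N-deactivated silica
Reagents that add atoms: trifluoromethanesulfonic anhydride, O=S(=O)(OS(=O)(=O)C(F)(F)F)C(F)(F)F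
Why: Bromine–lithium exchange gives 5, whose carbanion attacks the neighbouring silicon (retro-Brook 1,3-shift from O to C), driven by formation of phenoxide 6, which is triflated in the same flask. This is the standard route to ortho-silylaryl triflates and is established for the 3-methoxy analogue with the same crowding.

**Step 4**
Reactants: 8 3-hydroxy-4,5-dimethoxybenzaldehyde
Product: 9 3-(benzyloxy)-4,5-dimethoxybenzaldehyde
Conditions: BnBr (1.1 equiv), K2CO3, DMF, 50 °C
Reagents that add atoms: benzyl bromide, BrCc1ccccc1
Why: Williamson ether synthesis on the only acidic site; the aldehyde is not enolisable and is inert to carbonate.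

**Step 5**
Reactants: 9 3-(benzyloxy)-4,5-dimethoxybenzaldehyde
Product: 10 1-(benzyloxy)-5-(2,2-dibromoethenyl)-2,3-dimethoxybenzene
Conditions: CBr4 (1.5 equiv), PPh3 (3 equiv), CH2Cl2, 0 °C
Reagents that add atoms: carbon tetrabromide, BrC(Br)(Br)Br
Why: First stage of the Corey–Fuchs sequence, a Wittig-type dibromo-olefination by the ylide formed in the flask. The conditions are neutral and leave aryl ethers untouched.

**Step 6**
Reactants: 10 1-(benzyloxy)-5-(2,2-dibromoethenyl)-2,3-dimethoxybenzene
Product: 12 3-[3-(benzyloxy)-4,5-dimethoxyphenyl]prop-2-ynoic acid, via lithium arylacetylide 11 (not isolated)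
Conditions: n-BuLi (2.2 equiv), THF, −78 °C; dry CO2, −78 °C → rt; 1 M HCl
Reagents that add atoms: carbon dioxide, O=C=O
Why: Second stage of the Corey–Fuchs sequence (halogen–metal exchange, elimination with a Fritsch–Buttenberg–Wiechell type shift, deprotonation) gives 11, which is carboxylated directly. At −78 °C ring lithiation and Wittig rearrangement of the benzyl ether are too slow to compete, and the acid is purified by acid–base extraction.

**Step 7**
Reactants: 12 3-[3-(benzyloxy)-4,5-dimethoxyphenyl]prop-2-ynoic acid; 7 3,4,5-trimethoxy-2-(trimethylsilyl)phenyl trifluoromethanesulfonate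
Product: 16 3-[3-(benzyloxy)-4,5-dimethoxyphenyl]-1-(2-hydroxy-4,5,6-trimethoxyphenyl)prop-2-yn-1-one, via cesium arylpropiolate 13 (not isolated), via 3,4,5-trimethoxybenzyne 14 (not isolated), via ortho-anionic aryl ester 15 (not isolated)
Conditions: Cs2CO3 (0.5 equiv), MeOH, rt, evaporation, PhMe azeotrope, vacuum; then 7 (1.3 equiv), CsF (3 equiv), THF (0.03 M), sealed tube, 90 °C; cold 1 M HCl
Reagents that add atoms: none
Why: Fluoride attacks the silicon of 7 and triflate departs, so aryne 14 is released slowly (CsF is sparingly soluble in THF) in the presence of carboxylate 13. A carboxylate oxygen adds to the aryne carbon that becomes C8a, and the aryl anion 15 formed at C4a attacks its own ester carbonyl through a four-membered transition state, an anionic ortho-Fries type 1,3-shift of the acyl group from O to C that ends in the cesium phenoxide of 16 and forms C8a–O1 and C4a–C4 in one operation. The closest known reaction type is the formal insertion of arynes into the C–O bond of carboxylic acids (CsF, hot dilute THF), which gives ortho-hydroxyaryl ketones and is known to accept arylpropiolic acids. No ring is closed and no stereocentre is formed. The regioselectivity needed is oxygen at C8a and acyl at C4a: the C5 methoxy group flanking the triple bond withdraws electrons through the σ frame and distorts the aryne so that the remote carbon is the more electrophilic, the charge develops next to that oxygen, and the remote carbon (next to C8–H) is also the less hindered, while the C6 methoxy group acts weakly in the same sense and the C7 methoxy group only weakly against it. The chemoselectivity needed is acyl shift before protonation of 15, which would stop at the plain aryl ester, and this is why 12 is converted into its dried cesium salt, so that neither free acid nor bifluoride is present, and why the mixture is kept dilute. The lack of a proton source should also hold the product as its phenoxide, because conjugate addition to the ynone cannot be completed without protonating the resulting vinyl anion, so ring C should stay open until the cold acidic quench, and any 17 formed early lies on the route. Benzyl and methyl ethers are inert to fluoride.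

**Step 8**
Reactants: 16 3-[3-(benzyloxy)-4,5-dimethoxyphenyl]-1-(2-hydroxy-4,5,6-trimethoxyphenyl)prop-2-yn-1-one
Product: 17 2-[3-(benzyloxy)-4,5-dimethoxyphenyl]-5,6,7-trimethoxy-4H-chromen-4-one
Conditions: DMAP (0.2 equiv), DMF, 25–40 °C
Reagents that add atoms: none
Why: Nucleophile-catalysed intramolecular oxa-Michael cyclisation of an ortho-alkynoylphenol: DMAP adds to the β-carbon C2, and the phenoxide then displaces it at the same carbon by 6-endo addition–elimination, forming O1–C2. The α-carbon C3 is never electrophilic in this manifold, so the 5-exo path is closed.

**Step 9**
Reactants: 17 2-[3-(benzyloxy)-4,5-dimethoxyphenyl]-5,6,7-trimethoxy-4H-chromen-4-one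
Product: 18 2-(3-hydroxy-4,5-dimethoxyphenyl)-5,6,7-trimethoxy-4H-chromen-4-one (3'-hydroxy-5,6,7,4',5'-pentamethoxyflavone)
Conditions: H2 (1 atm), Pd/C (10 wt % Pd), EtOAc–MeOH, rt, stopped at one equivalent of H2
Reagents that add atoms: none
Why: Catalytic hydrogenolysis of a benzyl aryl ether; at one atmosphere the benzylic C–O bond should be cleaved well before the C2=C3 bond of the conjugated pyranone is touched. The neutral medium spares the C5 methoxy group, which Lewis-acid debenzylation would endanger.

## Compound list

1 | 3,4,5-trimethoxyphenol | COc1cc(O)cc(OC)c1OC | starting material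
2 | 2-bromo-3,4,5-trimethoxyphenol | COc1cc(O)c(Br)c(OC)c1OC | intermediate
3 | hexamethyldisilazane | C[Si](C)(C)N[Si](C)(C)C | starting material
4 | (2-bromo-3,4,5-trimethoxyphenoxy)trimethylsilane | COc1cc(O[Si](C)(C)C)c(Br)c(OC)c1OC | intermediate
5 | [2,3,4-trimethoxy-6-(trimethylsilyloxy)phenyl]lithium | [Li]c1c(O[Si](C)(C)C)cc(OC)c(OC)c1OC | intermediate
6 | lithium 3,4,5-trimethoxy-2-(trimethylsilyl)phenoxide | [Li+].[O-]c1cc(OC)c(OC)c(OC)c1[Si](C)(C)C | intermediate
7 | 3,4,5-trimethoxy-2-(trimethylsilyl)phenyl trifluoromethanesulfonate | COc1cc(OS(=O)(=O)C(F)(F)F)c([Si](C)(C)C)c(OC)c1OC | intermediate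
8 | 3-hydroxy-4,5-dimethoxybenzaldehyde | COc1cc(C=O)cc(O)c1OC | starting material
9 | 3-(benzyloxy)-4,5-dimethoxybenzaldehyde | COc1cc(C=O)cc(OCc2ccccc2)c1OC | intermediate
10 | 1-(benzyloxy)-5-(2,2-dibromoethenyl)-2,3-dimethoxybenzene | COc1cc(C=C(Br)Br)cc(OCc2ccccc2)c1OC | intermediate
11 | {[3-(benzyloxy)-4,5-dimethoxyphenyl]ethynyl}lithium | [Li]C#Cc1cc(OC)c(OC)c(OCc2ccccc2)c1 | intermediate
12 | 3-[3-(benzyloxy)-4,5-dimethoxyphenyl]prop-2-ynoic acid | COc1cc(C#CC(=O)O)cc(OCc2ccccc2)c1OC | intermediate
13 | cesium 3-[3-(benzyloxy)-4,5-dimethoxyphenyl]prop-2-ynoate | [Cs+].COc1cc(C#CC(=O)[O-])cc(OCc2ccccc2)c1OC | intermediate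
14 | 3,4,5-trimethoxybenzyne (1,2-didehydro-3,4,5-trimethoxybenzene) | COC1=CC#CC(OC)=C1OC | intermediate
15 | cesium salt of the C2 carbanion of 3,4,5-trimethoxyphenyl 3-[3-(benzyloxy)-4,5-dimethoxyphenyl]prop-2-ynoate | [Cs+].COc1cc(OC(=O)C#Cc2cc(OC)c(OC)c(OCc3ccccc3)c2)[c-]c(OC)c1OC | intermediate
16 | 3-[3-(benzyloxy)-4,5-dimethoxyphenyl]-1-(2-hydroxy-4,5,6-trimethoxyphenyl)prop-2-yn-1-one | COc1cc(C#CC(=O)c2c(O)cc(OC)c(OC)c2OC)cc(OCc2ccccc2)c1OC | intermediate
17 | 2-[3-(benzyloxy)-4,5-dimethoxyphenyl]-5,6,7-trimethoxy-4H-chromen-4-one | COc1cc(-c2cc(=O)c3c(OC)c(OC)c(OC)cc3o2)cc(OCc2ccccc2)c1OC | intermediate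
18 | 2-(3-hydroxy-4,5-dimethoxyphenyl)-5,6,7-trimethoxy-4H-chromen-4-one | COc1cc(-c2cc(=O)c3c(OC)c(OC)c(OC)cc3o2)cc(O)c1OC | target

## Step count and least certain steps

Total step count: 9. Longest linear sequence: 6 steps (steps 1–3 or steps 4–6, followed by steps 7–9).

**Step 7 (key step).**
- **Risk:** the most likely failure is protonation of the aryl anion before the acyl shift, so that the reaction ends as a plain O-arylation. Adventitious water or incompletely dried salt would cause this.
- **Further risks:** thermal decarboxylation of the propiolate, arylation of the product phenoxide by a second aryne, attack of the aryl anion on the alkyne terminus instead of the carbonyl, and early ring closure in the 5-exo mode during the hot period.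
- **Fallback:** it sets out from 1 and 10 and comes back at 16, replacing the aryne by a polar carbonyl addition. Phenol 1 is ortho-formylated with MgCl2, Et3N and paraformaldehyde (Casnati–Skattebøl formylation; both ortho positions are equivalent) to 2-hydroxy-4,5,6-trimethoxybenzaldehyde F1. F1 is deprotonated with one equivalent of n-BuLi and treated with acetylide 11, generated from 10 as in step 6. This gives rac-3-[3-(benzyloxy)-4,5-dimethoxyphenyl]-1-(2-hydroxy-4,5,6-trimethoxyphenyl)prop-2-yn-1-ol F2, which MnO2 in CH2Cl2 oxidises to 16.

**Step 8.**
- **Risk:** closure may leak into the 5-exo mode if simple base catalysis competes with nucleophilic catalysis. Addition of DMAP may also be slow, because C2 is deactivated by the electron-rich ring B and the carbonyl is twisted by its two ortho substituents.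
- **Fallback:** it sets out from 16 and comes back at 17, removing the alkyne before the ring is closed. Diethylamine in EtOH adds to the ynone to give the isolable push–pull alkene (E)-3-[3-(benzyloxy)-4,5-dimethoxyphenyl]-3-(diethylamino)-1-(2-hydroxy-4,5,6-trimethoxyphenyl)prop-2-en-1-one F3. Warming F3 in acetic acid closes O1–C2 by addition–elimination with loss of the amine, and only the six-membered ring can form.

**Step 3.**
- **Risk:** silyl migration into the position between two oxygen substituents may be incomplete. The aryllithium may be protonated or butylated. The very electron-rich arylsilane may undergo protodesilylation on acidic work-up or on silica.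
- **Fallback:** it sets out from 4 and comes back at 7, separating C-silylation from triflation. After the bromine–lithium exchange the mixture is quenched with Me3SiCl, which converts both 5 and 6 into trimethyl[2,3,4-trimethoxy-6-(trimethylsilyloxy)phenyl]silane F4. Mild methanolysis (K2CO3, MeOH) removes only the O-silyl group and gives 3,4,5-trimethoxy-2-(trimethylsilyl)phenol F5. F5 can be purified and is then triflated with Tf2O and pyridine in CH2Cl2 at 0 °C.

**Step 1.**
- **Risk:** a second bromination at the remaining ortho position, and oxidation of the electron-rich phenol toward a quinone.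
- **Fallback:** it sets out from 1 and comes back at 7, bypassing steps 1 to 3 by directed ortho-metalation. Isopropyl isocyanate with catalytic Et3N gives 3,4,5-trimethoxyphenyl N-isopropylcarbamate F6. N-Silylation in the flask (TBSOTf, TMEDA), lithiation with n-BuLi at −78 °C between the carbamate and the methoxy group, quenching with Me3SiCl and a mild acidic work-up give 3,4,5-trimethoxy-2-(trimethylsilyl)phenyl N-isopropylcarbamate F7. Cleavage with DBU and Et2NH in MeCN at 40 °C, followed by PhNTf2 in the same flask, gives 7.

**Step 9.**
- **Risk:** over-reduction of the C2=C3 bond, or stalling of the hydrogenolysis through poor solubility or poisoning of the catalyst by traces of DMAP or halide.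
- **Fallback:** it sets out from 17 and comes back at 18, exchanging reduction for acidolysis. Trifluoroacetic acid with pentamethylbenzene as benzyl cation scavenger cleaves the benzyl aryl ether, while methyl ethers, including the one on C5, are not attacked by a non-chelating Brønsted acid. No new compound lies on this way (entry F0).

## Further compounds

F1 | step 7 | 2-hydroxy-4,5,6-trimethoxybenzaldehyde | COc1cc(O)c(C=O)c(OC)c1OC
F2 | step 7 | rac-3-[3-(benzyloxy)-4,5-dimethoxyphenyl]-1-(2-hydroxy-4,5,6-trimethoxyphenyl)prop-2-yn-1-ol | COc1cc(C#CC(O)c2c(O)cc(OC)c(OC)c2OC)cc(OCc2ccccc2)c1OC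
F3 | step 8 | (E)-3-[3-(benzyloxy)-4,5-dimethoxyphenyl]-3-(diethylamino)-1-(2-hydroxy-4,5,6-trimethoxyphenyl)prop-2-en-1-one | CCN(CC)/C(c1cc(OC)c(OC)c(OCc2ccccc2)c1)=C/C(=O)c1c(O)cc(OC)c(OC)c1OC
F4 | step 3 | trimethyl[2,3,4-trimethoxy-6-(trimethylsilyloxy)phenyl]silane | COc1cc(O[Si](C)(C)C)c([Si](C)(C)C)c(OC)c1OC
F5 | step 3 | 3,4,5-trimethoxy-2-(trimethylsilyl)phenol | COc1cc(O)c([Si](C)(C)C)c(OC)c1OC
F6 | step 1 | 3,4,5-trimethoxyphenyl N-isopropylcarbamate | COc1cc(OC(=O)NC(C)C)cc(OC)c1OC
F7 | step 1 | 3,4,5-trimethoxy-2-(trimethylsilyl)phenyl N-isopropylcarbamate | COc1cc(OC(=O)NC(C)C)c([Si](C)(C)C)c(OC)c1OC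
F0 | step 9 | none | none
A1 | alternative 1 | 2',3',4'-trimethoxyacetophenone | CC(=O)c1ccc(OC)c(OC)c1OC
A2 | alternative 1 | methyl 3,4-dimethoxy-5-(tosyloxy)benzoate | COC(=O)c1cc(OC)c(OC)c(OS(=O)(=O)c2ccc(C)cc2)c1
A3 | alternative 1 | 1-(2,3,4-trimethoxyphenyl)-3-[3,4-dimethoxy-5-(tosyloxy)phenyl]propane-1,3-dione | COc1cc(C(=O)CC(=O)c2ccc(OC)c(OC)c2OC)cc(OS(=O)(=O)c2ccc(C)cc2)c1OC
A4 | alternative 1 | 3'-O-tosyl derivative of the target flavone | COc1cc(-c2cc(=O)c3c(OC)c(OC)c(OC)cc3o2)cc(OS(=O)(=O)c2ccc(C)cc2)c1OC
A5 | alternative 2 | (E)-3-[3-(benzyloxy)-4,5-dimethoxyphenyl]prop-2-enal | COc1cc(/C=C/C=O)cc(OCc2ccccc2)c1OC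
A6 | alternative 2 | rac-2-[3-(benzyloxy)-4,5-dimethoxyphenyl]-5,6,7-trimethoxy-2H-chromene | COc1cc(C2C=Cc3c(OC)c(OC)c(OC)cc3O2)cc(OCc2ccccc2)c1OC
A7 | alternative 2 | rac-2-[3-(benzyloxy)-4,5-dimethoxyphenyl]-5,6,7-trimethoxychroman-4-one | COc1cc(C2CC(=O)c3c(OC)c(OC)c(OC)cc3O2)cc(OCc2ccccc2)c1OC
A8 | alternative 3 | rac-2-[3-(benzyloxy)-4,5-dimethoxyphenyl]-4,5,6-trimethoxy-1-benzofuran-3(2H)-one | COc1cc(C2Oc3cc(OC)c(OC)c(OC)c3C2=O)cc(OCc2ccccc2)c1OC
A9 | alternative 3 | ({2-[3-(benzyloxy)-4,5-dimethoxyphenyl]-4,5,6-trimethoxy-1-benzofuran-3-yl}oxy)trimethylsilane | COc1cc(-c2oc3cc(OC)c(OC)c(OC)c3c2O[Si](C)(C)C)cc(OCc2ccccc2)c1OC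
A10 | alternative 3 | dichlorocarbene | Cl[C]Cl
A11 | alternative 3 | 2-[3-(benzyloxy)-4,5-dimethoxyphenyl]-3-chloro-5,6,7-trimethoxy-4H-chromen-4-one | COc1cc(-c2oc3cc(OC)c(OC)c(OC)c3c(=O)c2Cl)cc(OCc2ccccc2)c1OC
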